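**Plan**
- Retrosynthesis: cut C12–C13 (Negishi coupling with a Z-iodoenoate), then C8=C17 (Wittig), then the C5–C6 bond of ring B, then C9–C11 and C10–C9 (two enolate alkylations); this leads back to ketoisophorone as ring A.
- Forward: ring A (C1–C5, C10) comes from ketoisophorone; the C9–C8–C7–C6 chain and C11–C12 are attached at C10 and C9; ring B is closed last between C6 and C5; the side chain is finished after methylenation.
- Enabling feature: the ring-A carbonyl at C5 lies between the quaternary C4 (gem-dimethyl) and C10 (angular methyl). It has no α-hydrogen, so it survives every enolate step, accepts the C6 carbanion, and its carbinol can lose water only toward C6.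
- Stereochemistry: C2 from a CBS reduction; C10 by alkylation trans to the C2 benzyloxy group; C5 by hydrogenation of C5=C6 anti to the C10 methyl; C9 by equilibration next to the C8 ketone; 13Z from anti-hydroiodination and a stereoretentive coupling.

Key step: step 8

Remark: atoms carry labdane numbers (ring A: C1–C5, C10; ring B: C5–C10); β is the face of the C10 methyl group.

**Step 1**
Reactants: 1 ketoisophorone (2,6,6-trimethylcyclohex-2-ene-1,4-dione)
Product: 2 (R)-4-hydroxy-2,6,6-trimethylcyclohex-2-en-1-one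
Conditions: (S)-1-methyl-3,3-diphenyltetrahydro-1H,3H-pyrrolo[1,2-c][1,3,2]oxazaborole (10 mol %), catecholborane, toluene, −78 °C; MeOH quench
Reagents that add atoms: none
Why: In this Corey–Bakshi–Shibata reduction the catalyst–borane complex should reach only the carbonyl flanked by CH and CH2 (future C2), because the other carbonyl is shielded by the gem-dimethyl carbon and the methyl-bearing alkene carbon, and with the alkenyl branch as the large group hydride delivery should give the R alcohol.

**Step 2**
Reactants: 2 (R)-4-hydroxy-2,6,6-trimethylcyclohex-2-en-1-one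
Product: 3 (R)-4-(benzyloxy)-2,6,6-trimethylcyclohex-2-en-1-one
Conditions: BnOC(=NH)CCl3, CF3SO3H (5 mol %), CH2Cl2/cyclohexane, 0 °C → rt
Reagents that add atoms: benzyl 2,2,2-trichloroacetimidate, N=C(OCc1ccccc1)C(Cl)(Cl)Cl
Why: Acid-catalysed imidate O-benzylation avoids base, so the γ-oxygenated enone should be neither enolised nor epimerised.

**Step 3**
Reactants: 3 (R)-4-(benzyloxy)-2,6,6-trimethylcyclohex-2-en-1-one
Product: 5 2-[(1R,5R)-5-(benzyloxy)-1,3,3-trimethyl-2-oxocyclohexyl]-N-methoxy-N-methylacetamide, via lithium enolate 4 (not isolated)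
Conditions: LiBH(s-Bu)3, THF, −78 °C; then (Me2N)3PO, BrCH2C(O)N(OMe)Me, −78 → 0 °C
Reagents that add atoms: 2-bromo-N-methoxy-N-methylacetamide, BrCC(=O)N(C)OC
Why: In this reductive alkylation of an enone, conjugate hydride addition gives the only possible enolate, and the electrophile should enter axially on the half-chair that keeps the benzyloxy group equatorial, i.e. trans to C2–O, which sets C10 with the chain on the α-face and the methyl on the β-face.

**Step 4**
Reactants: 6 2-(benzyloxy)ethanol
Product: 7 2-(benzyloxy)ethyl trifluoromethanesulfonate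
Conditions: (CF3SO2)2O, 2,6-lutidine, CH2Cl2, −78 °C; used crude
Reagents that add atoms: trifluoromethanesulfonic anhydride, O=S(=O)(OS(=O)(=O)C(F)(F)F)C(F)(F)F
Why: O-sulfonylation of a primary alcohol should give a triflate reactive enough to alkylate a hindered enolate despite the β-oxygen.

**Step 5**
Reactants: 5 2-[(1R,5R)-5-(benzyloxy)-1,3,3-trimethyl-2-oxocyclohexyl]-N-methoxy-N-methylacetamide; 7 2-(benzyloxy)ethyl trifluoromethanesulfonate
Product: 9 4-(benzyloxy)-2-[(1R,5R)-5-(benzyloxy)-1,3,3-trimethyl-2-oxocyclohexyl]-N-methoxy-N-methylbutanamide, via amide lithium enolate 8 (not isolated)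
Conditions: LiN(i-Pr)2, THF, −78 °C; then 7, −78 → −30 °C
Reagents that add atoms: none
Why: In this amide enolate alkylation only the amide can be deprotonated because the ring ketone has no α-hydrogen; the new C9 centre is not controlled here and is corrected by equilibration in step 10.

**Step 6**
Reactants: 9 4-(benzyloxy)-2-[(1R,5R)-5-(benzyloxy)-1,3,3-trimethyl-2-oxocyclohexyl]-N-methoxy-N-methylbutanamide
Product: 10 (2R,4R)-4-(benzyloxy)-2-[6-(benzyloxy)-3-oxohex-1-en-4-yl]-2,6,6-trimethylcyclohexan-1-one
Conditions: CH2=CHMgBr, THF, −20 → 0 °C; poured into cold 1 M HCl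
Reagents that add atoms: vinylmagnesium bromide, C=C[Mg]Br
Why: In this Weinreb ketone synthesis the chelated tetrahedral intermediate should stop at mono-addition, and the ring ketone between two quaternary carbons should be too hindered to react.

**Step 7**
Reactants: 10 (2R,4R)-4-(benzyloxy)-2-[6-(benzyloxy)-3-oxohex-1-en-4-yl]-2,6,6-trimethylcyclohexan-1-one
Product: 12 (2R,4R)-4-(benzyloxy)-2-{3-(benzyloxy)-1-[2-(2-bromoethyl)-1,3-dioxolan-2-yl]propyl}-2,6,6-trimethylcyclohexan-1-one, via β-bromo ketone 11 (not isolated)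
Conditions: Me3SiBr, HOCH2CH2OH, CH2Cl2, 0 °C → rt
Reagents that add atoms: bromotrimethylsilane, C[Si](C)(C)Br; ethylene glycol, OCCO
Why: Conjugate hydrobromination of the vinyl ketone followed by dioxolane formation in the same flask should place the bromide on C6 and mask the C8 carbonyl, while the C5 ketone is too hindered to ketalise.

**Step 8**
Reactants: 12 (2R,4R)-4-(benzyloxy)-2-{3-(benzyloxy)-1-[2-(2-bromoethyl)-1,3-dioxolan-2-yl]propyl}-2,6,6-trimethylcyclohexan-1-one
Product: 13 2β,12-bis(benzyloxy)-5β-hydroxy-13,14,15,16,17-pentanorlabdan-8-one ethylene ketal (rings A/B cis-fused)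
Conditions: SmI2 (2.5 equiv), (Me2N)3PO, THF, 0 °C → rt; aq. NH4Cl
Reagents that add atoms: none
Why: Two single-electron transfers from divalent samarium should turn the primary C6–Br bond into a radical and then a C6–samarium species, which adds to the C5 carbonyl of ring A and closes ring B through the C5–C6 bond. The closest known reaction type is the samarium Barbier cyclization of ω-halo ketones. Ring B closes in the 6-exo-trig mode, with the carbonyl oxygen outside the new six-membered ring. The new C5 carbinol centre is controlled by C10, whose tether should reach the carbonyl only from the α-face and give the cis-fused 5β-alcohol; its configuration does not matter because C5 becomes planar in step 9 and is reset in step 10. The step needs chemoselectivity: reduction of the C–Br bond before the ketone, and carbonyl addition instead of enolisation or protonation. The substrate secures this because the C5 ketone between the quaternary C4 and C10 has no α-hydrogen and is too hindered for intermolecular coupling, and the C8 carbonyl is masked as the dioxolane.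

**Step 9**
Reactants: 13 2β,12-bis(benzyloxy)-5β-hydroxy-13,14,15,16,17-pentanorlabdan-8-one ethylene ketal
Product: 14 2β,12-bis(benzyloxy)-13,14,15,16,17-pentanorlabd-5-en-8-one ethylene ketal
Conditions: SOCl2, pyridine, 0 °C
Reagents that add atoms: none
Why: In this chlorosulfite-mediated dehydration only C6 carries β-hydrogens (C4 and C10 are quaternary), so a single alkene regioisomer should form, and the pyridine buffer should suppress a free C5 cation and its methyl shifts.

**Step 10**
Reactants: 14 2β,12-bis(benzyloxy)-13,14,15,16,17-pentanorlabd-5-en-8-one ethylene ketal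
Product: 16 2β,12-dihydroxy-13,14,15,16,17-pentanorlabdan-8-one, via diol ketal 15 (not isolated)
Conditions: H2 (4 atm), Pd(OH)2 on carbon, EtOH, rt; filtration; then 2 M HCl, THF, 40 °C
Reagents that add atoms: water, O
Why: Catalytic syn-hydrogenation should add to the α-face of C5=C6, because the β-face is covered by the C10 methyl and the axial C4 methyl, giving the 5α-H trans-decalin with hydrogenolysis of both benzyl ethers, and the following acid hydrolysis of the dioxolane should equilibrate C9 through the enol to the equatorial (β) side chain.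

**Step 11**
Reactants: 16 2β,12-dihydroxy-13,14,15,16,17-pentanorlabdan-8-one
Product: 17 13,14,15,16-tetranorlabd-8(17)-ene-2β,12-diol
Conditions: Ph3PCH3Br, KOt-Bu (excess), toluene, 90 °C
Reagents that add atoms: methyltriphenylphosphonium bromide, C[P+](c1ccccc1)(c1ccccc1)c1ccccc1.[Br-]
Why: Wittig methylenation with excess ylide (two alkoxides are formed first) should convert the hindered C8 ketone into the exocyclic alkene while C9 stays in its thermodynamic configuration.

**Step 12**
Reactants: 17 13,14,15,16-tetranorlabd-8(17)-ene-2β,12-diol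
Product: 18 12-iodo-13,14,15,16-tetranorlabd-8(17)-en-2β-ol
Conditions: PPh3, imidazole, I2 (premixed), CH2Cl2, 0 °C
Reagents that add atoms: iodine, II
Why: Appel-type iodination should take the primary C12 hydroxyl and leave the axial, doubly flanked C2 hydroxyl, and premixing the reagents should leave no free iodine for iodoetherification of the alkene.

**Step 13**
Reactants: 18 12-iodo-13,14,15,16-tetranorlabd-8(17)-en-2β-ol
Product: 19 12-iodo-13,14,15,16-tetranorlabd-8(17)-en-2β-yl acetate
Conditions: Ac2O, Et3N, 4-(dimethylamino)pyridine (cat.), CH2Cl2, rt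
Reagents that add atoms: acetic anhydride, CC(=O)OC(C)=O
Why: Nucleophile-catalysed acylation should acetylate the hindered secondary alcohol with retention at C2, under conditions too mild to quaternise the amine with the primary iodide.

**Step 14**
Reactants: 20 but-2-ynoic acid
Product: 21 (Z)-3-iodobut-2-enoic acid
Conditions: NaI, AcOH, 110 °C
Reagents that add atoms: sodium iodide, [Na+].[I-]
Why: Conjugate addition of iodide followed by protonation (anti hydroiodination of an ynoic acid) should place iodine cis to the carboxyl group.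

**Step 15**
Reactants: 21 (Z)-3-iodobut-2-enoic acid
Product: 22 2-(trimethylsilyl)ethyl (Z)-3-iodobut-2-enoate
Conditions: Me3SiCH2CH2OH, PPh3, diisopropyl azodicarboxylate, THF, 0 °C → rt
Reagents that add atoms: 2-(trimethylsilyl)ethanol, C[Si](C)(C)CCO
Why: Mitsunobu esterification activates the alcohol and not the acyl group, so the Z-iodoenoate should not isomerise by addition–elimination.

**Step 16**
Reactants: 19 12-iodo-13,14,15,16-tetranorlabd-8(17)-en-2β-yl acetate; 22 2-(trimethylsilyl)ethyl (Z)-3-iodobut-2-enoate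
Product: 24 2-(trimethylsilyl)ethyl 2β-acetoxylabda-8(17),13Z-dien-15-oate, via alkylzinc iodide 23 (not isolated)
Conditions: Zn dust, LiCl, THF, 40 °C; then 22, Pd(PPh3)4 (5 mol %), THF, rt
Reagents that add atoms: none
Why: In this Negishi coupling zinc should insert into the primary C–I bond without touching the acetate, and the zerovalent palladium catalyst should join C12 to C13 with retention of the Z geometry.

**Step 17**
Reactants: 24 2-(trimethylsilyl)ethyl 2β-acetoxylabda-8(17),13Z-dien-15-oate
Product: 25 2β-acetoxylabda-8(17),13Z-dien-15-oic acid (target)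
Conditions: Bu4NF, THF, 0 °C → rt; then aq. HCl to pH 3
Reagents that add atoms: none
Why: Fluoride-induced fragmentation of the 2-(trimethylsilyl)ethyl ester should free the acid under conditions that leave the hindered axial acetate, the exocyclic alkene and the Z-enoate untouched.

**Compound list**
1 | ketoisophorone (2,6,6-trimethylcyclohex-2-ene-1,4-dione) | CC1=CC(=O)CC(C)(C)C1=O | starting material
2 | (R)-4-hydroxy-2,6,6-trimethylcyclohex-2-en-1-one | CC1=C[C@H](O)CC(C)(C)C1=O | intermediate
3 | (R)-4-(benzyloxy)-2,6,6-trimethylcyclohex-2-en-1-one | CC1=C[C@H](OCc2ccccc2)CC(C)(C)C1=O | intermediate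
4 | lithium (S)-4-(benzyloxy)-2,6,6-trimethylcyclohex-1-en-1-olate | [Li+].[O-]C1=C(C)C[C@H](OCc2ccccc2)CC1(C)C | intermediate
5 | 2-[(1R,5R)-5-(benzyloxy)-1,3,3-trimethyl-2-oxocyclohexyl]-N-methoxy-N-methylacetamide | O=C1C(C)(C)C[C@@H](OCc2ccccc2)C[C@]1(C)CC(=O)N(C)OC | intermediate
6 | 2-(benzyloxy)ethanol | OCCOCc1ccccc1 | starting material
7 | 2-(benzyloxy)ethyl trifluoromethanesulfonate | O=S(=O)(OCCOCc1ccccc1)C(F)(F)F | intermediate
8 | lithium enolate of amide 5 | O=C1C(C)(C)C[C@@H](OCc2ccccc2)C[C@]1(C)C=C([O-])N(C)OC.[Li+] | intermediate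
9 | 4-(benzyloxy)-2-[(1R,5R)-5-(benzyloxy)-1,3,3-trimethyl-2-oxocyclohexyl]-N-methoxy-N-methylbutanamide (both epimers at butanamide C2 = labdane C9) | O=C1C(C)(C)C[C@@H](OCc2ccccc2)C[C@]1(C)C(CCOCc3ccccc3)C(=O)N(C)OC | intermediate
10 | (2R,4R)-4-(benzyloxy)-2-[6-(benzyloxy)-3-oxohex-1-en-4-yl]-2,6,6-trimethylcyclohexan-1-one (C9 epimers) | O=C1C(C)(C)C[C@@H](OCc2ccccc2)C[C@]1(C)C(CCOCc3ccccc3)C(=O)C=C | intermediate
11 | (2R,4R)-4-(benzyloxy)-2-[1-(benzyloxy)-6-bromo-4-oxohexan-3-yl]-2,6,6-trimethylcyclohexan-1-one (C9 epimers) | O=C1C(C)(C)C[C@@H](OCc2ccccc2)C[C@]1(C)C(CCOCc3ccccc3)C(=O)CCBr | intermediate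
12 | (2R,4R)-4-(benzyloxy)-2-{3-(benzyloxy)-1-[2-(2-bromoethyl)-1,3-dioxolan-2-yl]propyl}-2,6,6-trimethylcyclohexan-1-one (C9 epimers) | O=C1C(C)(C)C[C@@H](OCc2ccccc2)C[C@]1(C)C(CCOCc3ccccc3)C4(CCBr)OCCO4 | intermediate
13 | 2β,12-bis(benzyloxy)-5β-hydroxy-13,14,15,16,17-pentanorlabdan-8-one ethylene ketal (A/B cis-fused, C6 on the α-face, 10β-methyl; C9 epimers) | C12(OCCO1)CC[C@]3(O)C(C)(C)C[C@@H](OCc4ccccc4)C[C@]3(C)C2CCOCc5ccccc5 | intermediate
14 | 2β,12-bis(benzyloxy)-13,14,15,16,17-pentanorlabd-5-en-8-one ethylene ketal (C9 epimers) | C12(OCCO1)CC=C3C(C)(C)C[C@@H](OCc4ccccc4)C[C@]3(C)C2CCOCc5ccccc5 | intermediate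
15 | 2β,12-dihydroxy-13,14,15,16,17-pentanorlabdan-8-one ethylene ketal (5α-H; C9 epimers) | C12(OCCO1)CC[C@H]3C(C)(C)C[C@@H](O)C[C@]3(C)C2CCO | intermediate
16 | 2β,12-dihydroxy-13,14,15,16,17-pentanorlabdan-8-one (5α-H, 9α-H, 10β-methyl) | O=C1CC[C@H]2C(C)(C)C[C@@H](O)C[C@]2(C)[C@H]1CCO | intermediate
17 | 13,14,15,16-tetranorlabd-8(17)-ene-2β,12-diol | C=C1CC[C@H]2C(C)(C)C[C@@H](O)C[C@]2(C)[C@H]1CCO | intermediate
18 | 12-iodo-13,14,15,16-tetranorlabd-8(17)-en-2β-ol | C=C1CC[C@H]2C(C)(C)C[C@@H](O)C[C@]2(C)[C@H]1CCI | intermediate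
19 | 12-iodo-13,14,15,16-tetranorlabd-8(17)-en-2β-yl acetate | C=C1CC[C@H]2C(C)(C)C[C@@H](OC(C)=O)C[C@]2(C)[C@H]1CCI | intermediate
20 | but-2-ynoic acid | CC#CC(=O)O | starting material
21 | (Z)-3-iodobut-2-enoic acid | I/C(C)=C\C(=O)O | intermediate
22 | 2-(trimethylsilyl)ethyl (Z)-3-iodobut-2-enoate | I/C(C)=C\C(=O)OCC[Si](C)(C)C | intermediate
23 | (2β-acetoxy-13,14,15,16-tetranorlabd-8(17)-en-12-yl)zinc iodide | C=C1CC[C@H]2C(C)(C)C[C@@H](OC(C)=O)C[C@]2(C)[C@H]1CC[Zn]I | intermediate
24 | 2-(trimethylsilyl)ethyl 2β-acetoxylabda-8(17),13Z-dien-15-oate | C=C1CC[C@H]2C(C)(C)C[C@@H](OC(C)=O)C[C@]2(C)[C@H]1CC/C(C)=C\C(=O)OCC[Si](C)(C)C | intermediate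
25 | 2β-acetoxylabda-8(17),13Z-dien-15-oic acid, (2R,5S,9S,10S) | C=C1CC[C@H]2C(C)(C)C[C@@H](OC(C)=O)C[C@]2(C)[C@H]1CC/C(C)=C\C(=O)O | target

**Totals**
Total step count: 17. Longest linear sequence: 14 steps (steps 1–3, 5–13, 16, 17, from 1 to 25).

**Steps most likely to fail**

Step 8. The C6–samarium species may be protonated, or the very hindered C5 carbonyl may fail to accept it, so that simple reduction outruns ring closure. The fallback sets out from 12: Kornblum oxidation (NaHCO3, Me2SO, 100 °C) should give the keto aldehyde (2R,4R)-4-(benzyloxy)-2-{3-(benzyloxy)-1-[2-(2-oxoethyl)-1,3-dioxolan-2-yl]propyl}-2,6,6-trimethylcyclohexan-1-one F1. An intramolecular McMurry coupling of F1 (TiCl3, Zn–Cu couple, dimethoxyethane, reflux, high dilution) then forms C5=C6 directly and comes back to the route at 14, so step 9 is no longer needed.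

Step 3. Facial selectivity in the alkylation of the tetrasubstituted enolate may be poor (attack cis to the benzyloxy group), or the acidic α-bromo amide may transfer a proton to the enolate. The fallback sets out from 3 and puts C10 under catalyst control. Conjugate reduction with LiBH(s-Bu)3 and O-acylation with allyl chloroformate should give allyl (S)-4-(benzyloxy)-2,6,6-trimethylcyclohex-1-en-1-yl carbonate F2. A decarboxylative Tsuji allylation (Pd2(dba)3, (R)-4-tert-butyl-2-[2-(diphenylphosphino)phenyl]-4,5-dihydrooxazole, THF) should give (2S,4R)-2-allyl-4-(benzyloxy)-2,6,6-trimethylcyclohexan-1-one F3. Lemieux–Johnson cleavage (OsO4 cat., NaIO4) gives 2-[(1R,5R)-5-(benzyloxy)-1,3,3-trimethyl-2-oxocyclohexyl]acetaldehyde F4, Pinnick oxidation (NaClO2, NaH2PO4, 2-methyl-2-butene) gives 2-[(1R,5R)-5-(benzyloxy)-1,3,3-trimethyl-2-oxocyclohexyl]acetic acid F5, and carbodiimide coupling with N,O-dimethylhydroxylamine comes back to the route at 5.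

Step 10. Hydrogen delivery may show poor facial selectivity in the C9 epimer whose side chain sits axially on the α-face, and the hindered trisubstituted alkene may reduce slowly. The fallback sets out from 14 and uses a radical hydrogen-atom-transfer hydrogenation (Mn(dpm)3, PhSiH3, t-BuOOH, i-PrOH), in which the planar tertiary C5 radical should take its hydrogen from the α-face; this should give 2β,12-bis(benzyloxy)-13,14,15,16,17-pentanorlabdan-8-one ethylene ketal F6 (5α-H). Hydrogenolysis of the benzyl ethers and ketal hydrolysis (H2, Pd on carbon, EtOH, aq. HCl) then come back to the route at 16.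

**Further compounds**
F1 | step 8 | (2R,4R)-4-(benzyloxy)-2-{3-(benzyloxy)-1-[2-(2-oxoethyl)-1,3-dioxolan-2-yl]propyl}-2,6,6-trimethylcyclohexan-1-one | O=C1C(C)(C)C[C@@H](OCc2ccccc2)C[C@]1(C)C(CCOCc3ccccc3)C4(CC=O)OCCO4
F2 | step 3 | allyl (S)-4-(benzyloxy)-2,6,6-trimethylcyclohex-1-en-1-yl carbonate | C=CCOC(=O)OC1=C(C)C[C@H](OCc2ccccc2)CC1(C)C
F3 | step 3 | (2S,4R)-2-allyl-4-(benzyloxy)-2,6,6-trimethylcyclohexan-1-one | O=C1C(C)(C)C[C@@H](OCc2ccccc2)C[C@]1(C)CC=C
F4 | step 3 | 2-[(1R,5R)-5-(benzyloxy)-1,3,3-trimethyl-2-oxocyclohexyl]acetaldehyde | O=C1C(C)(C)C[C@@H](OCc2ccccc2)C[C@]1(C)CC=O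
F5 | step 3 | 2-[(1R,5R)-5-(benzyloxy)-1,3,3-trimethyl-2-oxocyclohexyl]acetic acid | O=C1C(C)(C)C[C@@H](OCc2ccccc2)C[C@]1(C)CC(=O)O
F6 | step 10 | 2β,12-bis(benzyloxy)-13,14,15,16,17-pentanorlabdan-8-one ethylene ketal (5α-H; C9 epimers) | C12(OCCO1)CC[C@H]3C(C)(C)C[C@@H](OCc4ccccc4)C[C@]3(C)C2CCOCc5ccccc5
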